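Assumption: the target has no stereocentre and its exocyclic carbon carries two bromines (no E/Z element), so it is one achiral compound and no asymmetric step is needed.

**Retrosynthetic overview**
1. Target 9 ← loss of HBr (E1cB) from the C4 gem-dibromide 8, which comes from double allylic bromination of enol lactone 6.
2. 6 (the only ring, with both exocyclic C–Br bonds) ← hypobromite cascade on terminal alkynoic acid 4: alkynyl C–H bromination, then 5-exo-dig bromolactonisation. This mirrors the haloperoxidase (HOBr) bromolactonisation thought to build the fimbrolide ring in Delisea.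
3. 4 ← hexanoic acid dianion + propargyl bromide.

**Step 1**
Reactants: 1 hexanoic acid; 2 propargyl bromide (3-bromoprop-1-yne)
Product: 4 2-butylpent-4-ynoic acid (racemic), via dilithium hexanoate enediolate 3 (not isolated)
Conditions: LDA (2.2 equiv), THF, 0 °C; then 2 (1.1 equiv), −78 °C → rt; aq. HCl work-up
Reagents that add atoms: none
Why: α-Alkylation of a carboxylic acid dianion (enediolate) with a primary propargylic bromide is a standard SN2 C–C bond formation; the new C2 stereocentre is racemic, which does not matter because C2 becomes sp2 in step 3.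

**Step 2**
Reactants: 4 2-butylpent-4-ynoic acid
Product: 6 3-butyl-5-(dibromomethylene)dihydrofuran-2(3H)-one (racemic), via sodium 5-bromo-2-butylpent-4-ynoate 5 (not isolated)
Conditions: Br2 (1.05 equiv), NaOH (3.1 equiv), H2O, 0 °C; then NaH2PO4 (to pH 7), CH2Cl2, Br2 (1.05 equiv), 0 °C
Reagents that add atoms: bromine, BrBr (the first equivalent is delivered as NaOBr)
Why: Proposed new method: at pH 14 the carboxylate is inert and hypobromite brominates only the acetylenic C–H (Straus-type bromination of an ω-alkynoate), and after the pH switch the second Br+ activates the bromoalkyne so that the carboxylate closes 5-exo-dig anti to it, giving the ring and the CBr2 group in one flask; the closest known reactions are the hypobromite bromination of terminal alkynoic acids and the NBS/bicarbonate halolactonisation of 4-pentynoic acids to halo enol lactones.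

**Step 3**
Reactants: 6 3-butyl-5-(dibromomethylene)dihydrofuran-2(3H)-one
Product: 9 4-bromo-3-butyl-5-(dibromomethylene)furan-2(5H)-one (target), via allylic monobromide 7 (not isolated), via allylic gem-dibromide 8 (not isolated)
Conditions: NBS (2.2 equiv), AIBN (cat.), PhCF3, hν, 60 °C; then Et3N (1.5 equiv), 0 °C
Reagents that add atoms: N-bromosuccinimide, BrN1C(=O)CCC1=O
Why: Wohl–Ziegler bromination attacks the only allylic C–H bonds (C4, next to the enol-ether C=C) twice, and Et3N then removes the acidic C3–H and expels one C4 bromide (E1cB dehydrobromination) to give the conjugated tetrasubstituted bromobutenolide, erasing the C3 stereocentre.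

**Compound list**
1 | hexanoic acid | CCCCCC(=O)O | starting material
2 | propargyl bromide (3-bromoprop-1-yne) | C#CCBr | starting material
3 | dilithium hexanoate enediolate | CCCCC=C([O-])[O-].[Li+].[Li+] | intermediate
4 | 2-butylpent-4-ynoic acid (racemic) | CCCCC(CC#C)C(=O)O | intermediate
5 | sodium 5-bromo-2-butylpent-4-ynoate (racemic) | CCCCC(CC#CBr)C(=O)[O-].[Na+] | intermediate
6 | 3-butyl-5-(dibromomethylene)dihydrofuran-2(3H)-one (racemic) | CCCCC1CC(=C(Br)Br)OC1=O | intermediate
7 | 4-bromo-3-butyl-5-(dibromomethylene)dihydrofuran-2(3H)-one (racemic, diastereomer mixture) | CCCCC1C(Br)C(=C(Br)Br)OC1=O | intermediate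
8 | 4,4-dibromo-3-butyl-5-(dibromomethylene)dihydrofuran-2(3H)-one (racemic) | CCCCC1C(Br)(Br)C(=C(Br)Br)OC1=O | intermediate
9 | 4-bromo-3-butyl-5-(dibromomethylene)furan-2(5H)-one (achiral) | CCCCC1=C(Br)C(=C(Br)Br)OC1=O | target

**Totals**
Total step count: 3. Longest linear sequence: 3 steps (1 → 4 → 6 → 9).

**Steps most likely to fail, with fallbacks**

Step 3 is the most likely to fail. The second bromination at the crowded C4 may be slow, and monobromide 7 can lose HBr to the unwanted C4–H butenolide. If the second bromine arrives with allylic transposition (giving the CBr3-substituted furan-2(3H)-one), Et3N should still funnel that isomer to 9 by vinylogous E1cB. The fallback sets out from 6 and installs the C4 bromine through a C4 oxygen instead. Brominate only once (NBS 1.05 equiv, hν) and isolate 7. Solvolyse it with silver trifluoroacetate in aqueous acetone to 3-butyl-5-(dibromomethylene)-4-hydroxydihydrofuran-2(3H)-one F6. Oxidise with Dess–Martin periodinane to the tetronic acid 3-butyl-5-(dibromomethylene)-4-hydroxyfuran-2(5H)-one F7. Convert its enol OH to bromide with oxalyl bromide and catalytic DMF (CH2Cl2, 0 °C → rt), which comes back to the route at 9.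

Step 2 is the second risk. The bromoalkyne may close 6-endo instead of 5-exo, and the enol lactone may hydrolyse in the aqueous phase. The fallback sets out from 4 and closes the ring on the plain terminal alkyne, where Markovnikov 5-exo closure is unambiguous. NBS, KHCO3 and catalytic Bu4NOH in CH2Cl2–H2O give (E)-5-(bromomethylene)-3-butyldihydrofuran-2(3H)-one F4. Br2 in CH2Cl2 at 0 °C adds across the enol-ether double bond to give 5-bromo-5-(dibromomethyl)-3-butyldihydrofuran-2(3H)-one F5. Et3N at 0 °C removes the acidic CHBr2 proton with loss of the C5 bromide, which comes back to the route at 6.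

Step 1 is the third risk. The strongly basic enediolate 3 may deprotonate the alkyne C–H of 2 or be alkylated twice. The fallback sets out from 2 and uses a soft malonate anion. Alkylate purchased diethyl 2-butylmalonate F1 with 2 (NaH, THF, 0 °C → rt) to give diethyl 2-butyl-2-(prop-2-yn-1-yl)malonate F2. Saponify (KOH, EtOH–H2O, reflux; then HCl) to 2-butyl-2-(prop-2-yn-1-yl)malonic acid F3. Decarboxylate neat at 150 °C, which comes back to the route at 4.

**Further compounds**
F1 | step 1 | diethyl 2-butylmalonate | CCCCC(C(=O)OCC)C(=O)OCC
F2 | step 1 | diethyl 2-butyl-2-(prop-2-yn-1-yl)malonate | CCCCC(CC#C)(C(=O)OCC)C(=O)OCC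
F3 | step 1 | 2-butyl-2-(prop-2-yn-1-yl)malonic acid | CCCCC(CC#C)(C(=O)O)C(=O)O
F4 | step 2 | (E)-5-(bromomethylene)-3-butyldihydrofuran-2(3H)-one (racemic) | CCCCC1C/C(=C\Br)OC1=O
F5 | step 2 | 5-bromo-5-(dibromomethyl)-3-butyldihydrofuran-2(3H)-one (racemic, diastereomer mixture) | CCCCC1CC(Br)(C(Br)Br)OC1=O
F6 | step 3 | 3-butyl-5-(dibromomethylene)-4-hydroxydihydrofuran-2(3H)-one (racemic, diastereomer mixture) | CCCCC1C(O)C(=C(Br)Br)OC1=O
F7 | step 3 | 3-butyl-5-(dibromomethylene)-4-hydroxyfuran-2(5H)-one | CCCCC1=C(O)C(=C(Br)Br)OC1=O
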